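**Plan**
Numbering is that of chroman (O1 to C8a). Ring A is the benzo ring and ring B is the aryl group on C2. The periphery is removed first: the five phenols become methyl ethers, the four formyl C–C bonds (C6, C8, C3', C5') are cut, and isobutyl at C4 is written as 2-methylprop-1-enyl.
The pyran ring is then cut at C2–C3 and C4–C4a in one operation, which gives an aryloxycarbenium ion (O1=C2 carrying rings A and B) and a diene.
Enabling feature: the C3–C4 unit holds isopropyl and the C4 side chain trans, as an (E)-alkene would deliver them. It lies between C2 (acetal-level, bonded to O1 and ring B) and C4a (an ortho carbon of the phloroglucinol-type ring A). The unsaturated C4 side chain makes this alkene half of a diene whose gem-dimethyl end decides which terminus bonds to C2.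
Forward: the diene (2 steps) and a mixed O-methyl O-aryl acetal (2 steps) are made separately and joined in step 5, which closes the only ring that has to be built. Hydrogenation, fourfold formylation and fivefold demethylation follow.
Stereochemistry: C2, C3 and C4 (2R,3R,4R, all-trans) all arise in step 5. The absolute sense comes from a chiral counter-anion and the relative sense from alkene geometry and chair-like closure. No later step creates a stereocentre.

Key step: step 5

Assumption: which antipode of the catalyst leads to the (2R,3R,4R) series cannot be derived in advance, so the (S,S) form is written and the equally accessible (R,R) form is used if the first run shows the opposite sense.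

**Step 1**
Reactants: 1 prenyl bromide (1-bromo-3-methylbut-2-ene)
Product: 2 diethyl (3-methylbut-2-en-1-yl)phosphonate
Conditions: P(OEt)3 (neat), 130 °C, distillation
Reagents that add atoms: triethyl phosphite CCOP(OCC)OCC
Why: Michaelis–Arbuzov reaction in which the phosphite displaces the primary allylic bromide and bromide then dealkylates the phosphonium salt, the volatile alkyl bromide distilling off and no stereocentre being involved.

**Step 2**
Reactants: 2 diethyl (3-methylbut-2-en-1-yl)phosphonate; 3 isobutyraldehyde
Product: 5 (E)-2,6-dimethylhepta-2,4-diene, via lithiated phosphonate 4 (not isolated)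
Conditions: n-BuLi, THF, −78 °C; then 3, DMPU, −78 °C to rt; distillation
Reagents that add atoms: none
Why: Horner–Wadsworth–Emmons olefination of an allylic phosphonate, in which carbanion 4 adds through its α-carbon and reversible addition followed by syn-elimination of phosphate, helped by the polar cosolvent, should favour the (E)-disubstituted double bond, while the trisubstituted one has no geometry to lose.

**Step 3**
Reactants: 6 2,4,6-trimethoxybenzaldehyde
Product: 7 2-(dimethoxymethyl)-1,3,5-trimethoxybenzene
Conditions: HC(OMe)3, p-TsOH·H2O (cat.), MeOH, 50 °C; NaOMe quench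
Reagents that add atoms: trimethyl orthoformate COC(OC)OC
Why: Acid-catalysed acetalisation in which the orthoformate consumes the water and so offsets the unfavourable equilibrium of a donor-stabilised, doubly ortho-substituted aldehyde, the acid being neutralised before concentration because 7 ionises easily.

**Step 4**
Reactants: 7 2-(dimethoxymethyl)-1,3,5-trimethoxybenzene; 8 3,5-dimethoxyphenol
Product: 10 (3,5-dimethoxyphenoxy)(methoxy)(2,4,6-trimethoxyphenyl)methane (racemic), via chloro ether 9 (not isolated)
Conditions: AcCl, ZnBr2 (cat.), toluene, 0 °C; then 8, i-Pr2NEt, 0 °C to rt; Et3N-deactivated SiO2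
Reagents that add atoms: none
Why: Acetal-to-α-chloro-ether exchange with an acyl chloride followed by Williamson-type O-alkylation of the phenol, the usual way to aryl alkyl acetals, where the amine keeps the medium basic so that kinetic attack through oxygen is not reversed into Friedel–Crafts attack through carbon, and where the racemic acetal centre is immaterial because it becomes planar in step 5.

**Step 5**
Reactants: 10 (3,5-dimethoxyphenoxy)(methoxy)(2,4,6-trimethoxyphenyl)methane; 5 (E)-2,6-dimethylhepta-2,4-diene
Product: 13 (2R,3R,4R)-3-isopropyl-5,7-dimethoxy-4-(2-methylprop-1-en-1-yl)-2-(2,4,6-trimethoxyphenyl)chroman, via aryloxycarbenium ion 11 (not isolated), via allyl cation 12 (not isolated)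
Conditions: (S,S)-IDPi [N,N'-bis(trifluoromethylsulfonyl) imidodiphosphorimidate of (S)-3,3'-bis(3,5-bis(trifluoromethyl)phenyl)-1,1'-bi-2-naphthol] (5 mol %), 5 (5 equiv), 5 Å MS, toluene, −40 °C, slow addition of 10; cold Et3N quench
Reagents that add atoms: none
Why: Proposed new method: the confined strong acid protonates the more basic and less hindered methoxy oxygen of 10, the sieves take up the methanol, and the (E)-aryloxycarbenium ion 11 stays paired with the chiral anion; 5 then bonds through its isopropyl-bearing terminus to the cationic carbon (C2–C3) to give allyl cation 12, an ortho carbon of ring A attacks the secondary allyl terminus (C4–C4a), and loss of the arenium proton regenerates the acid. The closest known reaction types are the SnCl4-promoted, racemic oxa-Povarov formal (4+2) of phenol-derived mixed acetals with simple alkenes and the imidodiphosphorimidate-catalysed additions of dienes and other weak π-nucleophiles to oxocarbenium ion pairs, so both the chiral-anion version and the use of one double bond of a diene as the two-carbon partner are untested. The pyran ring closes in a 6-exo-trig mode at the allyl cation (the C4a–C8a bond of the arene lies inside the new ring), which should be much faster than closure at the tertiary terminus to an eight-membered ring. C2 and C3 are created together in the first bond formation, where the anion blocks one face of 11 and orients the diene, which sets the absolute sense, and where the approach that turns isopropyl away from the doubly ortho-substituted ring B gives the 2,3-trans relation. C4 is set in the closure, which should pass through a chair-like arrangement with the 2-methylpropenyl group pseudo-equatorial and trans to isopropyl, the same relation that a concerted suprafacial addition to the (E)-double bond would give. The step needs attack at the more hindered diene terminus, which the gem-dimethyl end secures because only this mode leads to an allyl cation with a tertiary terminus; it needs no choice between the two ortho carbons of ring A, which are equivalent and each activated by O1, one ortho methoxy and one para methoxy group; and it needs diene capture to outrun Friedel–Crafts attack by a second molecule of 10, for which the excess of the small diene, the slow addition of 10 and the narrow catalyst pocket are relied on.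

**Step 6**
Reactants: 13 (2R,3R,4R)-3-isopropyl-5,7-dimethoxy-4-(2-methylprop-1-en-1-yl)-2-(2,4,6-trimethoxyphenyl)chroman
Product: 14 (2R,3R,4R)-4-isobutyl-3-isopropyl-5,7-dimethoxy-2-(2,4,6-trimethoxyphenyl)chroman
Conditions: H2 (1 atm), PtO2, EtOAc, rt
Reagents that add atoms: none
Why: Heterogeneous catalytic hydrogenation of the only C=C bond, which creates no stereocentre, with platinum chosen over palladium because it is less prone to move the double bond towards C4 (which would erase that centre) or to hydrogenolyse the hindered cyclic benzylic C2–O1 bond, a bond that flavan-type ethers normally keep under such conditions.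

**Step 7**
Reactants: 14 (2R,3R,4R)-4-isobutyl-3-isopropyl-5,7-dimethoxy-2-(2,4,6-trimethoxyphenyl)chroman
Product: 15 (2R,3R,4R)-2-(3,5-diformyl-2,4,6-trimethoxyphenyl)-4-isobutyl-3-isopropyl-5,7-dimethoxychroman-6,8-dicarbaldehyde
Conditions: Cl2CHOMe and TiCl4 (large excess, premixed), CH2Cl2, −78 °C, 14 added, then to rt; ice, aq HCl
Reagents that add atoms: dichloromethyl methyl ether COC(Cl)Cl; water O
Why: Rieche formylation in which the four free aromatic positions (C6 and C8 of ring A, C3' and C5' of ring B) each lie between two oxygen substituents so that exhaustive substitution has no regiochemical choice to make, double formylation of 5,7-dimethoxychromans and 2-alkyl-1,3,5-trimethoxybenzenes being established in formyl-phloroglucinol chemistry, and addition of 14 to the premixed electrophile in the cold letting ring B be deactivated before TiCl4 can ionise C2–O1.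

**Step 8**
Reactants: 15 (2R,3R,4R)-2-(3,5-diformyl-2,4,6-trimethoxyphenyl)-4-isobutyl-3-isopropyl-5,7-dimethoxychroman-6,8-dicarbaldehyde
Product: 16 sideroxylonal C, (2R,3R,4R)-2-(3,5-diformyl-2,4,6-trihydroxyphenyl)-5,7-dihydroxy-4-isobutyl-3-isopropylchroman-6,8-dicarbaldehyde
Conditions: BBr3 (excess), CH2Cl2, −78 °C to rt; ice water
Reagents that add atoms: none
Why: Lewis-acid cleavage of aryl methyl ethers in which each of the five methoxy groups is ortho to a formyl group so that chelation assists every cleavage, while the boron-complexed formyl groups of ring B disfavour ionisation at C2 and the three stereocentres, none of them enolisable, should be retained.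

**Compound list**
1 | prenyl bromide | CC(C)=CCBr | starting material
2 | diethyl (3-methylbut-2-en-1-yl)phosphonate | CCOP(=O)(CC=C(C)C)OCC | intermediate
3 | isobutyraldehyde | CC(C)C=O | starting material
4 | lithiated diethyl (3-methylbut-2-en-1-yl)phosphonate (not isolated) | [Li+].CCOP(=O)([CH-]C=C(C)C)OCC | intermediate
5 | (E)-2,6-dimethylhepta-2,4-diene | CC(C)/C=C/C=C(C)C | intermediate
6 | 2,4,6-trimethoxybenzaldehyde | COc1cc(OC)c(C=O)c(OC)c1 | starting material
7 | 2-(dimethoxymethyl)-1,3,5-trimethoxybenzene | COC(OC)c1c(OC)cc(OC)cc1OC | intermediate
8 | 3,5-dimethoxyphenol | COc1cc(O)cc(OC)c1 | starting material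
9 | 2-[chloro(methoxy)methyl]-1,3,5-trimethoxybenzene (not isolated) | COC(Cl)c1c(OC)cc(OC)cc1OC | intermediate
10 | (3,5-dimethoxyphenoxy)(methoxy)(2,4,6-trimethoxyphenyl)methane, racemic | COC(Oc1cc(OC)cc(OC)c1)c1c(OC)cc(OC)cc1OC | intermediate
11 | (3,5-dimethoxyphenyl)[(2,4,6-trimethoxyphenyl)methylidene]oxonium, paired with the IDPi anion (not isolated) | COc1cc(OC)cc([O+]=Cc2c(OC)cc(OC)cc2OC)c1 | intermediate
12 | allyl cation after C2–C3 bond formation, (2R,3S) in chroman numbering (not isolated) | CC(C)=C[CH+][C@@H](C(C)C)[C@@H](Oc1cc(OC)cc(OC)c1)c1c(OC)cc(OC)cc1OC | intermediate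
13 | (2R,3R,4R)-3-isopropyl-5,7-dimethoxy-4-(2-methylprop-1-en-1-yl)-2-(2,4,6-trimethoxyphenyl)chroman | CC(C)=C[C@H]1c2c(OC)cc(OC)cc2O[C@@H](c2c(OC)cc(OC)cc2OC)[C@@H]1C(C)C | intermediate
14 | (2R,3R,4R)-4-isobutyl-3-isopropyl-5,7-dimethoxy-2-(2,4,6-trimethoxyphenyl)chroman | CC(C)C[C@H]1c2c(OC)cc(OC)cc2O[C@@H](c2c(OC)cc(OC)cc2OC)[C@@H]1C(C)C | intermediate
15 | (2R,3R,4R)-2-(3,5-diformyl-2,4,6-trimethoxyphenyl)-4-isobutyl-3-isopropyl-5,7-dimethoxychroman-6,8-dicarbaldehyde | CC(C)C[C@H]1c2c(OC)c(C=O)c(OC)c(C=O)c2O[C@@H](c2c(OC)c(C=O)c(OC)c(C=O)c2OC)[C@@H]1C(C)C | intermediate
16 | sideroxylonal C | CC(C)C[C@H]1c2c(O)c(C=O)c(O)c(C=O)c2O[C@@H](c2c(O)c(C=O)c(O)c(C=O)c2O)[C@@H]1C(C)C | target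

Total step count: 8.
Longest linear sequence: 6 (steps 3 to 8, or equally steps 1, 2 and 5 to 8).

**Steps most likely to fail**

**Step 5.** Several processes could defeat it.
- The acetal may ionise in the wrong sense, losing the phenol instead of methanol, and the benzylic carbon may then migrate from oxygen to carbon.
- Friedel–Crafts self-condensation may outrun diene capture.
- The acid may oligomerise the diene.
- Facial selectivity within the ion pair may be poor.
- The product may epimerise at C2 by acid-induced re-opening of the C2–O1 bond.

The fallback uses known chemistry: the inverse-demand hetero-Diels–Alder reaction of an ortho-quinone methide of ring A with a ring-B styrene. It sets out from 8 and 6 and returns to the route at 14.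
- Friedel–Crafts acylation of 8 with isovaleric acid in BF3·OEt2 should give the chelated ketone 1-(2-hydroxy-4,6-dimethoxyphenyl)-3-methylbutan-1-one F1. NaBH4 reduces it to 2-(1-hydroxy-3-methylbutyl)-3,5-dimethoxyphenol F2.
- In parallel, i-BuMgBr adds to 6 to give 3-methyl-1-(2,4,6-trimethoxyphenyl)butan-1-ol F3. A trace of p-TsOH dehydrates it to (E)-1,3,5-trimethoxy-2-(3-methylbut-1-en-1-yl)benzene F4.
- A BINOL-derived phosphoric acid such as (R)-TRIP (3,3'-bis(2,4,6-triisopropylphenyl)-BINOL hydrogen phosphate) dehydrates F2 to 3,5-dimethoxy-6-(3-methylbutylidene)cyclohexa-2,4-dien-1-one F5, held by hydrogen bonding to the phosphate.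
- F5 takes up F4, with the isopropyl-bearing carbon of the styrene bonding to the methide carbon (C3–C4) and the phenolic oxygen bonding to the benzylic carbon (O1–C2).
- The (E)-styrene should give 2,3-trans and the usual endo approach 2,4-cis, which is the all-trans chroman 14 with the isobutyl group already saturated.
- Any shortfall in enantiomeric purity is made up by preparative chromatography on a chiral phase at this stage.

**Step 7.** The reaction may stall after one formyl group per ring, because the first-formed cationic adduct deactivates the ring. TiCl4 may open C2–O1 before ring B is deactivated, leading to epimerisation or elimination. Partial demethylation ortho to new formyl groups may give inseparable mixtures.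
The fallback inverts the order of the last two operations. It sets out from 14 and returns at 16.
- BBr3 in CH2Cl2 cleaves the five methyl ethers to (2R,3R,4R)-4-isobutyl-3-isopropyl-2-(2,4,6-trihydroxyphenyl)chroman-5,7-diol F6.
- The free phloroglucinol rings of F6 are far more nucleophilic than their ethers.
- Vilsmeier–Haack formylation (POCl3, DMF, EtOAc, rt, aqueous hydrolysis) is known to place two formyl groups on phloroglucinol and its C-alkyl derivatives. It then fills all four positions without a strong Lewis acid and gives 16 directly.

**Step 4.** Chloride may attack the O-methyl group of the chloro ether, which would lose the methyl group and return the aldehyde. The phenol may attack through carbon. The product may hydrolyse during purification.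
The fallback reaches the acetal from a lower oxidation level. It sets out from 6 and 8 and returns at 10.
- NaBH4 reduces 6 to (2,4,6-trimethoxyphenyl)methanol F7.
- A Mitsunobu reaction with 8 (PPh3, DIAD, THF) gives 2-[(3,5-dimethoxyphenoxy)methyl]-1,3,5-trimethoxybenzene F8, a robust benzyl aryl ether.
- DDQ with methanol, 2,6-di-tert-butylpyridine and 4 Å MS in CH2Cl2 at 0 °C abstracts hydride from the benzylic CH2, as in the oxidative acetal formation of methoxybenzyl ethers.
- This gives cation 11, which methanol traps as 10 under buffered conditions that contain no chloride.

**Further compounds**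
F1 | step 5 | 1-(2-hydroxy-4,6-dimethoxyphenyl)-3-methylbutan-1-one | CC(C)CC(=O)c1c(O)cc(OC)cc1OC
F2 | step 5 | 2-(1-hydroxy-3-methylbutyl)-3,5-dimethoxyphenol, racemic | CC(C)CC(O)c1c(O)cc(OC)cc1OC
F3 | step 5 | 3-methyl-1-(2,4,6-trimethoxyphenyl)butan-1-ol, racemic | CC(C)CC(O)c1c(OC)cc(OC)cc1OC
F4 | step 5 | (E)-1,3,5-trimethoxy-2-(3-methylbut-1-en-1-yl)benzene | CC(C)/C=C/c1c(OC)cc(OC)cc1OC
F5 | step 5 | 3,5-dimethoxy-6-(3-methylbutylidene)cyclohexa-2,4-dien-1-one | CC(C)CC=C1C(=O)C=C(OC)C=C1OC
F6 | step 7 | (2R,3R,4R)-4-isobutyl-3-isopropyl-2-(2,4,6-trihydroxyphenyl)chroman-5,7-diol | CC(C)C[C@H]1c2c(O)cc(O)cc2O[C@@H](c2c(O)cc(O)cc2O)[C@@H]1C(C)C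
F7 | step 4 | (2,4,6-trimethoxyphenyl)methanol | COc1cc(OC)c(CO)c(OC)c1
F8 | step 4 | 2-[(3,5-dimethoxyphenoxy)methyl]-1,3,5-trimethoxybenzene | COc1cc(OC)cc(OCc2c(OC)cc(OC)cc2OC)c1
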